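**Strategy**

The 4,7-oxygen bridge (O–C4(OH)–C5=C6–C7) is read as a masked (Z)-γ-hydroxy enone, the product of a Kornblum–DeLaMare rearrangement. Its precursor is endoperoxide 23, a 1,2-dioxine spanning C4 and C7 of the ten-membered carbocycle. Base removes the C4 hydrogen; one peroxide oxygen leaves the ten-membered dioxacycle, and the nine-membered oxacycle (O, C4, C3, C2, C1, C10, C9, C8, C7), the dihydrofuran, the hemiketal and the enone-derived alkene appear in one operation. The peroxide comes from singlet oxygen and a (Z,Z)-1,3-diene closed by metathesis; (R)-α-phellandrene supplies the cyclohexene, an Evans alkylation C3, a CBS reduction C8.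

Key step: step 18

Remark on numbering: locants C1–C14 are those of the bicyclo[8.4.0]tetradecane skeleton of the target (C1/C10 ring fusion, C3 CH–CO2Me, C4 hemiketal carbon, C7 C–CH3, C8 CH–O-acyl, C11 =C–CH3, C14 CH–iPr).

Assumption: C3 lies α to a masked ketone and can epimerize through the ring-opened β-keto ester. The drawn C3 configuration (ester pointing away from the ring interior, gauche to the hemiketal OH and able to accept its hydrogen bond) is taken to be the thermodynamically preferred one. The route also installs it under kinetic control before the key step.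

**Route**

Step 1
Reactants: 1 (R)-α-phellandrene
Product: 2 (1R,5R,6R)-8,8-dichloro-2-methyl-5-(propan-2-yl)bicyclo[4.2.0]oct-2-en-7-one
Conditions: Cl3CCOCl, Zn–Cu couple, Et2O, sonication, 0 °C → rt
Reagents that add atoms: trichloroacetyl chloride, ClC(=O)C(Cl)(Cl)Cl (source of dichloroketene)
Why: Ketene–alkene [2+2] cycloaddition, in which dichloroketene adds to the disubstituted alkene of the diene on the face anti to isopropyl with its carbonyl carbon at the diene terminus, fixing the cis ring fusion (future C1, C10) relative to C14.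

Step 2
Reactants: 2 dichlorocyclobutanone
Product: 3 (1R,5R,6R)-2-methyl-5-(propan-2-yl)bicyclo[4.2.0]oct-2-en-7-one
Conditions: Zn dust, AcOH, 70 °C
Reagents that add atoms: none
Why: Zinc-mediated reductive dechlorination of the α,α-dichloro ketone, which touches no stereocentre.

Step 3
Reactants: 3 cyclobutanone
Product: 4 (1R,5R,6R,8E)-8-[(dimethylamino)methylidene]-2-methyl-5-(propan-2-yl)bicyclo[4.2.0]oct-2-en-7-one
Conditions: tBuOCH(NMe2)2 (neat), 60 °C
Reagents that add atoms: Bredereck's reagent, CN(C)C(OC(C)(C)C)N(C)C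
Why: Aminomethylenation with Bredereck's reagent at the only α-methylene of the ketone, which introduces the future C8 carbon.

Step 4
Reactants: 4 enaminone
Product: 5 methyl (1R,2R,6R)-2-(2,2-dimethoxyethyl)-3-methyl-6-(propan-2-yl)cyclohex-3-ene-1-carboxylate
Conditions: p-TsOH·H2O (1.5 equiv), MeOH, 65 °C
Reagents that add atoms: methanol, CO
Why: Acid-mediated retro-Claisen cleavage of the strained vinylogous amide by methanol opens the four-membered ring to a methyl ester (future C2) and, after methanolysis of the iminium, a dimethyl acetal (future C9–C8), leaving two cis arms trans to isopropyl.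

Step 5
Reactants: 5 ester acetal
Product: 6 [(1R,2R,6R)-2-(2,2-dimethoxyethyl)-3-methyl-6-(propan-2-yl)cyclohex-3-en-1-yl]methanol
Conditions: LiAlH4, Et2O, 0 °C
Reagents that add atoms: none
Why: Hydride reduction of the ester to the primary alcohol, which also removes the epimerizable α-ester position at C1.

Step 6
Reactants: 6 primary alcohol
Product: 7 [(1R,2R,6R)-2-(2,2-dimethoxyethyl)-3-methyl-6-(propan-2-yl)cyclohex-3-en-1-yl]methyl trifluoromethanesulfonate
Conditions: Tf2O, 2,6-lutidine, CH2Cl2, −78 °C; used at once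
Reagents that add atoms: trifluoromethanesulfonic anhydride, O=S(=O)(OS(=O)(=O)C(F)(F)F)C(F)(F)F
Why: O-Sulfonylation at low temperature gives the very reactive leaving group needed because the β-branched carbon (future C2) must be attacked by a thermally fragile imide enolate.

Step 7
Reactants: 8 (4R)-4-benzyl-1,3-oxazolidin-2-one; 9 (2E)-but-2-enoyl chloride
Product: 11 (4R)-4-benzyl-3-[(2E)-but-2-enoyl]-1,3-oxazolidin-2-one, via lithium oxazolidinide 10 (not isolated)
Conditions: n-BuLi, THF, −78 °C; then 9, −78 → 0 °C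
Reagents that add atoms: none
Why: N-Acylation of the lithiated auxiliary by the acid chloride.

Step 8
Reactants: 11 crotonyl imide; 7 triflate
Product: 13 (4R)-4-benzyl-3-[(2R)-2-{[(1R,2R,6R)-2-(2,2-dimethoxyethyl)-3-methyl-6-(propan-2-yl)cyclohex-3-en-1-yl]methyl}but-3-enoyl]-1,3-oxazolidin-2-one, via sodium dienolate 12 (not isolated)
Conditions: NaN(SiMe3)2, THF, −78 °C; then 7, −78 → −40 °C
Reagents that add atoms: none
Why: Evans auxiliary-controlled deconjugative alkylation, in which γ-deprotonation gives the chelated (Z)-dienolate that is alkylated at its α-carbon on the face opposite the benzyl group, setting C3 (R) and leaving the vinyl group for metathesis.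

Step 9
Reactants: 13 alkylated imide
Product: 14 methyl (2R)-2-{[(1R,2R,6R)-2-(2,2-dimethoxyethyl)-3-methyl-6-(propan-2-yl)cyclohex-3-en-1-yl]methyl}but-3-enoate
Conditions: MeMgBr, MeOH, CH2Cl2, 0 °C
Reagents that add atoms: methanol, CO
Why: Transesterification by bromomagnesium methoxide cleaves the exocyclic imide carbonyl under weakly basic conditions, so that neither C3 nor the β,γ-position of the alkene is disturbed.

Step 10
Reactants: 14 ester acetal
Product: 15 methyl (2R)-2-{[(1R,2R,6R)-3-methyl-2-(2-oxoethyl)-6-(propan-2-yl)cyclohex-3-en-1-yl]methyl}but-3-enoate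
Conditions: p-TsOH·H2O (cat.), acetone/H2O, rt
Reagents that add atoms: water, O
Why: Mild acid hydrolysis of the dimethyl acetal liberates the C8 aldehyde without enolizing the α-vinyl ester.

Step 11
Reactants: 16 prop-2-enal
Product: 17 (3Z)-4-iodopenta-1,3-diene
Conditions: EtPPh3Br, n-BuLi, THF, rt; I2, −78 °C; NaN(SiMe3)2, −20 °C; then 16, −78 °C → rt
Reagents that add atoms: ethyltriphenylphosphonium bromide, CC[P+](c1ccccc1)(c1ccccc1)c1ccccc1.[Br-]; iodine, II
Why: Stork–Zhao-type olefination with the α-iodo ylide, which gives the (Z)-iodoalkene with iodine cis to the vinyl group, the geometry later required at C6=C7.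

Step 12
Reactants: 15 aldehyde; 17 dienyl iodide
Product: 19 methyl (2R)-2-{[(1R,2R,6R)-2-[(3Z)-2-hydroxy-3-methylhexa-3,5-dien-1-yl]-3-methyl-6-(propan-2-yl)cyclohex-3-en-1-yl]methyl}but-3-enoate as both carbinol epimers, via dienylchromium dichloride 18 (not isolated)
Conditions: CrCl2 (4 equiv), NiCl2 (1 mol %), DMSO, rt
Reagents that add atoms: none
Why: Nozaki–Hiyama–Kishi coupling, in which the alkenylchromium species (trivalent chromium) adds to the aldehyde chemoselectively in the presence of the ester and with retention of alkene geometry, the uncontrolled C8 centre being corrected in steps 13 and 14.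

Step 13
Reactants: 19 allylic alcohol (epimers)
Product: 20 methyl (2R)-2-{[(1R,2R,6R)-3-methyl-2-[(3Z)-3-methyl-2-oxohexa-3,5-dien-1-yl]-6-(propan-2-yl)cyclohex-3-en-1-yl]methyl}but-3-enoate
Conditions: Dess–Martin periodinane, NaHCO3, CH2Cl2, 0 °C
Reagents that add atoms: none
Why: Buffered Dess–Martin oxidation converges both epimers to the (Z)-dienone without acid- or base-induced alkene isomerization.

Step 14
Reactants: 20 dienone
Product: 21 methyl (2R)-2-{[(1R,2R,6R)-2-[(2S,3Z)-2-hydroxy-3-methylhexa-3,5-dien-1-yl]-3-methyl-6-(propan-2-yl)cyclohex-3-en-1-yl]methyl}but-3-enoate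
Conditions: (R)-Me-CBS oxazaborolidine [(3aR)-1-methyl-3,3-diphenyltetrahydro-1H,3H-pyrrolo[1,2-c][1,3,2]oxazaborole] (20 mol %), catecholborane, toluene, −78 °C
Reagents that add atoms: none
Why: CBS reduction under reagent control, the α-methyl alkenyl group acting as the large substituent so that the (R)-catalyst delivers hydride to give the (S)-carbinol at C8.

Step 15
Reactants: 21 dienol
Product: 22 methyl (1R,3R,4Z,6Z,8S,10R,14R)-8-hydroxy-7,11-dimethyl-14-(propan-2-yl)bicyclo[8.4.0]tetradeca-4,6,11-triene-3-carboxylate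
Conditions: second-generation Grubbs catalyst (H2IMes)(PCy3)Cl2Ru=CHPh (10 mol %), 1,4-benzoquinone (20 mol %), toluene (1 mM), 80 °C
Reagents that add atoms: none
Why: Ring-closing metathesis between the two terminal alkenes, held syn by the cis-disubstituted cyclohexene, should close the ten-membered ring with the C4=C5 bond Z, the (Z,Z)-1,3-diene being the strain-minimized isomer under reversible conditions, while the trisubstituted alkenes stay inert.

Step 16
Reactants: 22 ring dienol
Product: 23 methyl (1R,3R,4R,7S,8S,10R,14R)-4,7-epidioxy-8-hydroxy-7,11-dimethyl-14-(propan-2-yl)bicyclo[8.4.0]tetradeca-5,11-diene-3-carboxylate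
Conditions: O2, visible light, 5,10,15,20-tetraphenylporphyrin (1 mol %), CH2Cl2, −40 °C
Reagents that add atoms: dioxygen, O=O
Why: Singlet-oxygen [4+2] cycloaddition to the cisoid ring diene, in which the C8–C3 arc of the carbocycle covers one diene face and allylic strain places the C8 and C3 hydrogens (not OH and CO2Me) inside the diene, so that oxygen, assisted by hydrogen bonding to the outward C8 hydroxyl, should add to the open face and set C7 (S), with C4 following from suprafacial addition.

Step 17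
Reactants: 24 1-methyl-1H-imidazole-4-carbaldehyde
Product: 25 (2E)-3-(1-methyl-1H-imidazol-4-yl)prop-2-enoic acid
Conditions: malonic acid, pyridine, piperidine (cat.), 100 °C
Reagents that add atoms: malonic acid, OC(=O)CC(=O)O
Why: Knoevenagel–Doebner condensation with decarboxylation gives the (E)-acrylic acid.

Step 18
Reactants: 23 endoperoxide; 25 N-methylurocanic acid
Product: 28 the target, via urocanoyl endoperoxide 26 (not isolated), via hydroxy enone 27 (not isolated)
Conditions: DCC, DMAP (0.2 equiv), CH2Cl2/DMF, 0 °C → rt; then Et3N (0.5 equiv), rt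
Reagents that add atoms: none
Why: Steglich esterification first acylates the only free hydroxyl (C8); triethylamine then effects a Kornblum–DeLaMare rearrangement, in which E2-type removal of the C4 hydrogen (the only hydrogen on a peroxide-bearing carbon, C7 being quaternary) with O–O cleavage gives the (Z)-γ-hydroxy enone 27, whose C7 hydroxyl adds to the C4 ketone. The net change is excision of one oxygen from the ten-membered 1,2-dioxa ring (O, O, C4, C3, C2, C1, C10, C9, C8, C7) to leave the nine-membered oxacycle of the target; the closest known reaction type is the amine-catalysed conversion of 3,6-dihydro-1,2-dioxines into 2,5-dihydrofuran-2-ols. The dihydrofuran closes by 5-exo-trig addition of the tertiary hydroxyl to the enone carbonyl, and this same bond closes the nine-membered oxacycle transannularly across the carbocycle. The new stereocentre C4 is dictated by C7, because the oxygen bridge can span only one face of the ring, while C7 and C8 are carried over unchanged and C3 should remain, or equilibrate to, the drawn epimer. The step needs regioselective deprotonation, secured by the quaternary C7, and closure through the C7 rather than the C8 oxygen, secured by prior acylation of C8.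

**Compound list**

1 | (5R)-2-methyl-5-(propan-2-yl)cyclohexa-1,3-diene, (R)-α-phellandrene | CC1=CC[C@H](C(C)C)C=C1 | starting material
2 | (1R,5R,6R)-8,8-dichloro-2-methyl-5-(propan-2-yl)bicyclo[4.2.0]oct-2-en-7-one | O=C1[C@@H]2[C@@H](C(C)C)CC=C(C)[C@@H]2C1(Cl)Cl | intermediate
3 | (1R,5R,6R)-2-methyl-5-(propan-2-yl)bicyclo[4.2.0]oct-2-en-7-one | O=C1[C@@H]2[C@@H](C(C)C)CC=C(C)[C@@H]2C1 | intermediate
4 | (1R,5R,6R,8E)-8-[(dimethylamino)methylidene]-2-methyl-5-(propan-2-yl)bicyclo[4.2.0]oct-2-en-7-one | O=C1[C@@H]2[C@@H](C(C)C)CC=C(C)[C@@H]2/C1=C\N(C)C | intermediate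
5 | methyl (1R,2R,6R)-2-(2,2-dimethoxyethyl)-3-methyl-6-(propan-2-yl)cyclohex-3-ene-1-carboxylate | COC(=O)[C@@H]1[C@@H](C(C)C)CC=C(C)[C@@H]1CC(OC)OC | intermediate
6 | [(1R,2R,6R)-2-(2,2-dimethoxyethyl)-3-methyl-6-(propan-2-yl)cyclohex-3-en-1-yl]methanol | OC[C@@H]1[C@@H](C(C)C)CC=C(C)[C@@H]1CC(OC)OC | intermediate
7 | [(1R,2R,6R)-2-(2,2-dimethoxyethyl)-3-methyl-6-(propan-2-yl)cyclohex-3-en-1-yl]methyl trifluoromethanesulfonate | O=S(=O)(OC[C@@H]1[C@@H](C(C)C)CC=C(C)[C@@H]1CC(OC)OC)C(F)(F)F | intermediate
8 | (4R)-4-benzyl-1,3-oxazolidin-2-one | O=C1N[C@H](Cc2ccccc2)CO1 | starting material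
9 | (2E)-but-2-enoyl chloride | C/C=C/C(Cl)=O | starting material
10 | lithium salt of 8 (N-lithio oxazolidinone) | [Li+].O=C1[N-][C@H](Cc2ccccc2)CO1 | intermediate
11 | (4R)-4-benzyl-3-[(2E)-but-2-enoyl]-1,3-oxazolidin-2-one | C/C=C/C(=O)N1[C@H](Cc2ccccc2)COC1=O | intermediate
12 | sodium (Z)-dienolate of 11 | [Na+].[O-]/C(=C\C=C)N1[C@H](Cc2ccccc2)COC1=O | intermediate
13 | (4R)-4-benzyl-3-[(2R)-2-{[(1R,2R,6R)-2-(2,2-dimethoxyethyl)-3-methyl-6-(propan-2-yl)cyclohex-3-en-1-yl]methyl}but-3-enoyl]-1,3-oxazolidin-2-one | O=C1OC[C@@H](Cc2ccccc2)N1C(=O)[C@@H](C=C)C[C@@H]1[C@@H](C(C)C)CC=C(C)[C@@H]1CC(OC)OC | intermediate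
14 | methyl (2R)-2-{[(1R,2R,6R)-2-(2,2-dimethoxyethyl)-3-methyl-6-(propan-2-yl)cyclohex-3-en-1-yl]methyl}but-3-enoate | COC(=O)[C@@H](C=C)C[C@@H]1[C@@H](C(C)C)CC=C(C)[C@@H]1CC(OC)OC | intermediate
15 | methyl (2R)-2-{[(1R,2R,6R)-3-methyl-2-(2-oxoethyl)-6-(propan-2-yl)cyclohex-3-en-1-yl]methyl}but-3-enoate | COC(=O)[C@@H](C=C)C[C@@H]1[C@@H](C(C)C)CC=C(C)[C@@H]1CC=O | intermediate
16 | prop-2-enal (acrolein) | C=CC=O | starting material
17 | (3Z)-4-iodopenta-1,3-diene | C/C(I)=C/C=C | intermediate
18 | [(2Z)-penta-2,4-dien-2-yl]chromium dichloride | C/C(=C/C=C)[Cr](Cl)Cl | intermediate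
19 | methyl (2R)-2-{[(1R,2R,6R)-2-[(3Z)-2-hydroxy-3-methylhexa-3,5-dien-1-yl]-3-methyl-6-(propan-2-yl)cyclohex-3-en-1-yl]methyl}but-3-enoate, both carbinol epimers | COC(=O)[C@@H](C=C)C[C@@H]1[C@@H](C(C)C)CC=C(C)[C@@H]1CC(O)/C(C)=C\C=C | intermediate
20 | methyl (2R)-2-{[(1R,2R,6R)-3-methyl-2-[(3Z)-3-methyl-2-oxohexa-3,5-dien-1-yl]-6-(propan-2-yl)cyclohex-3-en-1-yl]methyl}but-3-enoate | COC(=O)[C@@H](C=C)C[C@@H]1[C@@H](C(C)C)CC=C(C)[C@@H]1CC(=O)/C(C)=C\C=C | intermediate
21 | methyl (2R)-2-{[(1R,2R,6R)-2-[(2S,3Z)-2-hydroxy-3-methylhexa-3,5-dien-1-yl]-3-methyl-6-(propan-2-yl)cyclohex-3-en-1-yl]methyl}but-3-enoate | COC(=O)[C@@H](C=C)C[C@@H]1[C@@H](C(C)C)CC=C(C)[C@@H]1C[C@H](O)/C(C)=C\C=C | intermediate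
22 | methyl (1R,3R,4Z,6Z,8S,10R,14R)-8-hydroxy-7,11-dimethyl-14-(propan-2-yl)bicyclo[8.4.0]tetradeca-4,6,11-triene-3-carboxylate | COC(=O)[C@@H]1C[C@@H]2[C@@H](C(C)C)CC=C(C)[C@@H]2C[C@H](O)/C(C)=C\C=C/1 | intermediate
23 | methyl (1R,3R,4R,7S,8S,10R,14R)-4,7-epidioxy-8-hydroxy-7,11-dimethyl-14-(propan-2-yl)bicyclo[8.4.0]tetradeca-5,11-diene-3-carboxylate | COC(=O)[C@@H]1C[C@@H]2[C@@H](C(C)C)CC=C(C)[C@@H]2C[C@H](O)[C@]2(C)C=C[C@H]1OO2 | intermediate
24 | 1-methyl-1H-imidazole-4-carbaldehyde | Cn1cnc(C=O)c1 | starting material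
25 | (2E)-3-(1-methyl-1H-imidazol-4-yl)prop-2-enoic acid (N-methylurocanic acid) | Cn1cnc(/C=C/C(=O)O)c1 | intermediate
26 | 8-O-[(2E)-3-(1-methyl-1H-imidazol-4-yl)prop-2-enoyl] ester of endoperoxide 23 | COC(=O)[C@@H]1C[C@@H]2[C@@H](C(C)C)CC=C(C)[C@@H]2C[C@H](OC(=O)/C=C/c2cn(C)cn2)[C@]2(C)C=C[C@H]1OO2 | intermediate
27 | methyl (1R,3R,5Z,7S,8S,10R,14R)-7-hydroxy-7,11-dimethyl-8-{[(2E)-3-(1-methyl-1H-imidazol-4-yl)prop-2-enoyl]oxy}-4-oxo-14-(propan-2-yl)bicyclo[8.4.0]tetradeca-5,11-diene-3-carboxylate | COC(=O)[C@@H]1C[C@@H]2[C@@H](C(C)C)CC=C(C)[C@@H]2C[C@H](OC(=O)/C=C/c2cn(C)cn2)[C@](O)(C)/C=C\C1=O | intermediate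
28 | methyl (1R,3R,4R,7S,8S,10R,14R)-4,7-epoxy-4-hydroxy-7,11-dimethyl-8-{[(2E)-3-(1-methyl-1H-imidazol-4-yl)prop-2-enoyl]oxy}-14-(propan-2-yl)bicyclo[8.4.0]tetradeca-5,11-diene-3-carboxylate | COC(=O)[C@@H]1C[C@@H]2[C@@H](C(C)C)CC=C(C)[C@@H]2C[C@H](OC(=O)/C=C/c2cn(C)cn2)[C@]2(C)C=C[C@@]1(O)O2 | target

**Step count**

Total step count: 18. Longest linear sequence: 15 steps (steps 1–6, 8–10, 12–16 and 18).

**Steps most likely to fail**

Step 16 (photooxygenation). The cycloaddition may be slow because the medium-ring diene is twisted out of planarity. Ene-type hydroperoxidation at the trisubstituted cyclohexene or at the C7 methyl may then compete, and facial selectivity may erode. Fallback: it sets out from 22 and comes back at 23. Ground-state O2 is used under one-electron-oxidation catalysis with tris(4-bromophenyl)aminium hexachloroantimonate, (4-BrC6H4)3N·SbCl6 (5 mol %), in CH2Cl2 at −78 °C. This is a radical-cation chain cycloaddition that selects the most easily oxidized π system, the conjugated diene, and has no ene channel. No new compound is made (F0).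

Step 15 (ring-closing metathesis). Oligomerization may outrun closure of the strained ten-membered ring, the C4=C5 bond may form with E geometry, or the free allylic hydroxyl may divert the ruthenium carbene. Fallback: it sets out from 20 and comes back at 22. The ring is closed at the ketone oxidation level, where C8 is sp2 and no hydroxyl is present, under the catalyst and dilution of step 15. This should give the cyclic dienone methyl (1R,3R,4Z,6Z,10R,14R)-7,11-dimethyl-8-oxo-14-(propan-2-yl)bicyclo[8.4.0]tetradeca-4,6,11-triene-3-carboxylate F1. The C8 carbinol is then set in the ring by the (R)-CBS/catecholborane reduction of step 14.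

Step 8 (auxiliary-controlled alkylation). Substitution at the β-branched carbon may be too slow for the imide enolate, which decomposes on warming. The neighbouring acetal oxygen may capture the triflate, or the enolate may act as a base and eliminate it. Fallback: it sets out from 6 and comes back at 14. The alcohol is converted (I2, PPh3, imidazole, CH2Cl2) into the iodide (1R,2R,6R)-1-(iodomethyl)-2-(2,2-dimethoxyethyl)-3-methyl-6-(propan-2-yl)cyclohex-3-ene F2. This is alkylated at the α-carbon by the lithium dienolate of methyl (2E)-but-2-enoate (LDA, THF/DMPU, −78 → 0 °C). The product is 14 together with its C3 epimer, methyl (2S)-2-{[(1R,2R,6R)-2-(2,2-dimethoxyethyl)-3-methyl-6-(propan-2-yl)cyclohex-3-en-1-yl]methyl}but-3-enoate F3. The epimers are separated, or carried on, since C3 converges at the hemiketal stage under the stated assumption.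

**Further compounds**

F0 | step 16 | none | none
F1 | step 15 | methyl (1R,3R,4Z,6Z,10R,14R)-7,11-dimethyl-8-oxo-14-(propan-2-yl)bicyclo[8.4.0]tetradeca-4,6,11-triene-3-carboxylate | COC(=O)[C@@H]1C[C@@H]2[C@@H](C(C)C)CC=C(C)[C@@H]2CC(=O)/C(C)=C\C=C/1
F2 | step 8 | (1R,2R,6R)-1-(iodomethyl)-2-(2,2-dimethoxyethyl)-3-methyl-6-(propan-2-yl)cyclohex-3-ene | IC[C@@H]1[C@@H](C(C)C)CC=C(C)[C@@H]1CC(OC)OC
F3 | step 8 | methyl (2S)-2-{[(1R,2R,6R)-2-(2,2-dimethoxyethyl)-3-methyl-6-(propan-2-yl)cyclohex-3-en-1-yl]methyl}but-3-enoate | COC(=O)[C@H](C=C)C[C@@H]1[C@@H](C(C)C)CC=C(C)[C@@H]1CC(OC)OC
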